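**Plan**

1. Feature: with the chain numbered C1 (guaiacyl-bearing ring carbon) to C7 (benzylic CH2), the pyran oxygen on C5 and the hydroxyl on C6 are a vicinal threo pair that can both bond to C1. With C1 at the ketone level the target is therefore a 6,8-dioxabicyclo[3.2.1]octane aryl ketal.
2. Retrosynthesis: cut C1–H (hydride to the aryl oxocarbenium ion of that ketal), then the ketal bonds O–C5 and C6–O–C1 (back to a δ,ε-cis-epoxy aryl ketone), then the epoxide (Z-alkene, alkyne), then C4–C5, C1–C2 and C6–C7.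
3. Forward: an aryl dithiane (C1), (R)-epichlorohydrin (C2–C4) and an aryl-propyne (C5–C7) give the chain. One acid step closes the pyran and dioxolane rings of the ketal. Hydride then opens the dioxolane ring and leaves the 2,6-cis tetrahydropyran.
4. Stereochemistry: C3 comes from (R)-epichlorohydrin as the epimer of the target and directs the vanadium epoxidation that fixes C5/C6. Anti opening at C5 gives the (5S,6S) threo pair. C3 is inverted by a Mitsunobu reaction while the C6 oxygen is held in the ketal. C1 is set by axial hydride delivery.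

Key step: step 9

Remark: the hydroxyl-directed vanadium epoxidation of a carbinol-substituted (Z)-homoallylic alcohol is assumed to follow the chair vanadate model and give the 1,3-syn epoxy alcohol; because the ketone oxygen must enter C5 anti to that epoxide oxygen, the directing C3 hydroxyl has to be the epimer of the target and is inverted after the key step.

**Route**

Step 1
Reactants: 1 4-(benzyloxy)benzyl chloride; 2 ethynylmagnesium bromide
Product: 3 1-(benzyloxy)-4-(prop-2-yn-1-yl)benzene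
Conditions: HC≡CMgBr (0.5 M in THF), CuCl (10 mol%), THF, 50 °C
Reagents that add atoms: ethynylmagnesium bromide (compound 2), C#C[Mg]Br
Why: Copper-catalysed coupling of an alkynyl Grignard reagent with an activated benzylic chloride (sp3–sp substitution) is the standard entry to 3-aryl-1-propynes; no stereocentre is formed and a neutral work-up should avoid isomerisation to the allene.

Step 2
Reactants: 4 4-(benzyloxy)-3-methoxybenzaldehyde
Product: 5 2-[4-(benzyloxy)-3-methoxyphenyl]-1,3-dithiane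
Conditions: HS(CH2)3SH, BF3·OEt2 (cat.), CH2Cl2, 0 °C → rt
Reagents that add atoms: propane-1,3-dithiol, SCCCS
Why: Lewis-acid-catalysed dithioacetalisation of an aryl aldehyde turns C1 into an acyl-anion equivalent (Corey–Seebach umpolung); the aryl benzyl ether tolerates catalytic BF3·OEt2 at this temperature.

Step 3
Reactants: 5 2-[4-(benzyloxy)-3-methoxyphenyl]-1,3-dithiane; 6 (R)-epichlorohydrin
Product: 9 (R)-2-({2-[4-(benzyloxy)-3-methoxyphenyl]-1,3-dithian-2-yl}methyl)oxirane, via 2-lithio-2-[4-(benzyloxy)-3-methoxyphenyl]-1,3-dithiane 7 (not isolated), via lithium (R)-1-chloro-3-{2-[4-(benzyloxy)-3-methoxyphenyl]-1,3-dithian-2-yl}propan-2-olate 8 (not isolated)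
Conditions: n-BuLi, THF, −78 °C; then 6, −78 °C → rt
Reagents that add atoms: none
Why: Corey–Seebach alkylation in which the lithiated dithiane opens the epoxide of epichlorohydrin at its CH2 terminus and the resulting alkoxide displaces chloride on warming, so the C–O bond of the stereocentre is never broken and (R)-epichlorohydrin gives the (R)-epoxide that becomes C3.

Step 4
Reactants: 9 (R)-2-({2-[4-(benzyloxy)-3-methoxyphenyl]-1,3-dithian-2-yl}methyl)oxirane; 3 1-(benzyloxy)-4-(prop-2-yn-1-yl)benzene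
Product: 11 (S)-1-{2-[4-(benzyloxy)-3-methoxyphenyl]-1,3-dithian-2-yl}-6-[4-(benzyloxy)phenyl]hex-4-yn-2-ol, via lithium 3-[4-(benzyloxy)phenyl]prop-1-yn-1-ide 10 (not isolated)
Conditions: 3, n-BuLi, THF, −78 °C; BF3·OEt2; then 9, −78 °C
Reagents that add atoms: none
Why: Yamaguchi–Hirao alkynylation in which the lithium acetylide (formed at −78 °C, where the terminal C–H is removed in preference to the benzylic-propargylic one) opens the BF3-activated terminal epoxide at its CH2 carbon, forming C4–C5 and leaving the C3–O bond and its configuration untouched.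

Step 5
Reactants: 11 (S)-1-{2-[4-(benzyloxy)-3-methoxyphenyl]-1,3-dithian-2-yl}-6-[4-(benzyloxy)phenyl]hex-4-yn-2-ol
Product: 12 (S)-1-[4-(benzyloxy)-3-methoxyphenyl]-7-[4-(benzyloxy)phenyl]-3-hydroxyhept-5-yn-1-one
Conditions: MeI, CaCO3, MeCN–H2O (9:1), 45 °C
Reagents that add atoms: water, O
Why: Alkylative hydrolysis of the dithiane (S-methylation, then hydrolysis of the thionium ion) under buffered, near-neutral conditions should spare the β-hydroxy ketone from dehydration and the skipped aryl-alkyne from isomerisation, and it removes sulfur before the palladium and peroxide steps.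

Step 6
Reactants: 12 (S)-1-[4-(benzyloxy)-3-methoxyphenyl]-7-[4-(benzyloxy)phenyl]-3-hydroxyhept-5-yn-1-one
Product: 13 (S,Z)-1-[4-(benzyloxy)-3-methoxyphenyl]-7-[4-(benzyloxy)phenyl]-3-hydroxyhept-5-en-1-one
Conditions: H2 (1 atm), Lindlar catalyst, quinoline, EtOAc, rt
Reagents that add atoms: none
Why: Lindlar semi-hydrogenation (syn addition of H2 on poisoned palladium) should give the Z-alkene without touching the aryl benzyl ethers or the aryl ketone.

Step 7
Reactants: 13 (S,Z)-1-[4-(benzyloxy)-3-methoxyphenyl]-7-[4-(benzyloxy)phenyl]-3-hydroxyhept-5-en-1-one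
Product: 14 (S)-1-[4-(benzyloxy)-3-methoxyphenyl]-4-{(2R,3S)-3-[4-(benzyloxy)benzyl]oxiran-2-yl}-3-hydroxybutan-1-one
Conditions: VO(acac)2 (5 mol%), t-BuOOH (in decane), CH2Cl2, 0 °C
Reagents that add atoms: tert-butyl hydroperoxide, CC(C)(C)OO
Why: Hydroxyl-directed vanadium epoxidation of a (Z)-homoallylic alcohol, in which oxygen is delivered within a chair-like vanadate ester with the C3 substituent equatorial and the allylic conformation fixed by A(1,3) strain of the Z-alkene, so that the epoxide oxygen should enter syn to the C3 hydroxyl and the (3S) carbinol should set the (5R,6S) cis-epoxide with retention of alkene geometry.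

Step 8
Reactants: 14 (S)-1-[4-(benzyloxy)-3-methoxyphenyl]-4-{(2R,3S)-3-[4-(benzyloxy)benzyl]oxiran-2-yl}-3-hydroxybutan-1-one
Product: 15 (S)-1-[4-(benzyloxy)-3-methoxyphenyl]-4-{(2R,3S)-3-[4-(benzyloxy)benzyl]oxiran-2-yl}-3-(tert-butyldimethylsilyloxy)butan-1-one
Conditions: TBSCl, imidazole, DMF, 0 °C → rt
Reagents that add atoms: tert-butyldimethylsilyl chloride, CC(C)(C)[Si](C)(C)Cl
Why: Silylation with TBSCl/imidazole (mild and not Lewis acidic) masks the C3 hydroxyl, whose 5-endo attack on C6 would otherwise compete with the ketone in the next step; the β-hydroxy ketone and the epoxide should tolerate imidazole at room temperature.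

Step 9
Reactants: 15 (S)-1-[4-(benzyloxy)-3-methoxyphenyl]-4-{(2R,3S)-3-[4-(benzyloxy)benzyl]oxiran-2-yl}-3-(tert-butyldimethylsilyloxy)butan-1-one
Product: 17 (1S,3S,5S,7S)-5-[4-(benzyloxy)-3-methoxyphenyl]-7-exo-[4-(benzyloxy)benzyl]-3-endo-(tert-butyldimethylsilyloxy)-6,8-dioxabicyclo[3.2.1]octane (chain numbering 3S,5S,6S), via the hydroxy oxocarbenium ion (2S,4S)-6-[4-(benzyloxy)-3-methoxyphenyl]-2-{(1S)-2-[4-(benzyloxy)phenyl]-1-hydroxyethyl}-4-(tert-butyldimethylsilyloxy)-3,4-dihydro-2H-pyran-1-ium 16 (not isolated)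
Conditions: CSA (10 mol%), CH2Cl2, 0 °C → rt
Reagents that add atoms: none
Why: The acid activates the cis-epoxide and the carbonyl oxygen of the electron-rich aryl ketone attacks C5 from the side opposite its C–O bond (6-exo-tet, chair-like), which forms O–C5 with inversion and gives oxocarbenium ion 16; the freed C6 hydroxyl then adds to C1 and closes the dioxolane ring (formally 5-endo-trig at the C1=O+ bond, the usual mode of dioxolane formation from an oxocarbenium ion). The closest known reaction type is the acid-catalysed isomerisation of δ,ε-epoxy ketones to 6,8-dioxabicyclo[3.2.1]octanes. C5 is controlled by the stereospecific anti (SN2-like) opening and C6 keeps its C–O bond, so the cis-epoxide should give the threo (5S,6S) pair with the benzyl group exo, and the ketal carbon C1 can only take the one configuration that the two-atom bridge allows. The step needs attack at C5 (6-exo) and not at C6 (7-endo), which the ring size and the absence of any cation-stabilising group at C6 secure, and it needs the ketone and not the C3 oxygen as nucleophile, which the silyl ether secures. The 4-benzyloxy-3-methoxyphenyl group stabilises the oxocarbenium ion and the bicyclic ketal is the thermodynamic sink, so the endo (axial) silyloxy group should be tolerated.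

Step 10
Reactants: 17 (1S,3S,5S,7S)-5-[4-(benzyloxy)-3-methoxyphenyl]-7-exo-[4-(benzyloxy)benzyl]-3-endo-(tert-butyldimethylsilyloxy)-6,8-dioxabicyclo[3.2.1]octane
Product: 18 (1S,3S,5S,7S)-5-[4-(benzyloxy)-3-methoxyphenyl]-7-exo-[4-(benzyloxy)benzyl]-6,8-dioxabicyclo[3.2.1]octan-3-endo-ol
Conditions: TBAF, THF, rt
Reagents that add atoms: none
Why: Fluoride-mediated desilylation, to which the ketal and the benzyl ethers are inert, leaves the C3 hydroxyl as the only free hydroxyl because the C6 oxygen is part of the ketal.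

Step 11
Reactants: 18 (1S,3S,5S,7S)-5-[4-(benzyloxy)-3-methoxyphenyl]-7-exo-[4-(benzyloxy)benzyl]-6,8-dioxabicyclo[3.2.1]octan-3-endo-ol
Product: 19 (1S,3R,5S,7S)-5-[4-(benzyloxy)-3-methoxyphenyl]-7-exo-[4-(benzyloxy)benzyl]-6,8-dioxabicyclo[3.2.1]octan-3-exo-yl 4-nitrobenzoate
Conditions: 4-O2NC6H4CO2H, PPh3, DIAD, toluene, 0 °C → rt
Reagents that add atoms: 4-nitrobenzoic acid, O=C(O)c1ccc(cc1)[N+](=O)[O-]
Why: Mitsunobu esterification with inversion, in which the endo (axial) oxyphosphonium ion is displaced by 4-nitrobenzoate from the open exo face in an SN2 step (the known endo-to-exo inversion of 3-hydroxybicyclo[3.2.1]octanes), turns C3 into the configuration of the target, and the acidic pronucleophile should limit E2 elimination.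

Step 12
Reactants: 19 (1S,3R,5S,7S)-5-[4-(benzyloxy)-3-methoxyphenyl]-7-exo-[4-(benzyloxy)benzyl]-6,8-dioxabicyclo[3.2.1]octan-3-exo-yl 4-nitrobenzoate
Product: 20 (1S,3R,5S,7S)-5-[4-(benzyloxy)-3-methoxyphenyl]-7-exo-[4-(benzyloxy)benzyl]-6,8-dioxabicyclo[3.2.1]octan-3-exo-ol
Conditions: K2CO3 (cat.), MeOH–THF, rt
Reagents that add atoms: none
Why: Base-catalysed transesterification (methanolysis) of the activated 4-nitrobenzoate cleaves the acyl–oxygen bond, so C3 keeps its new configuration, and the ketal is stable to base.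

Step 13
Reactants: 20 (1S,3R,5S,7S)-5-[4-(benzyloxy)-3-methoxyphenyl]-7-exo-[4-(benzyloxy)benzyl]-6,8-dioxabicyclo[3.2.1]octan-3-exo-ol
Product: 22 (2S,4S,6R)-2-{(1S)-2-[4-(benzyloxy)phenyl]-1-hydroxyethyl}-6-[4-(benzyloxy)-3-methoxyphenyl]tetrahydro-2H-pyran-4-ol, via its bis(trimethylsilyl) ether 21 (not isolated)
Conditions: Et3SiH, TMSOTf, CH2Cl2, −78 → −30 °C; then 1 M aq. HCl, THF, rt
Reagents that add atoms: none
Why: Ionic hydrogenation of an aryl ketal, in which TMSOTf silylates the free hydroxyl and the dioxolane oxygen (the axial bond from C1 to the C6 oxygen, antiperiplanar to a lone pair of the pyran oxygen, ionises to the six-membered aryl oxocarbenium ion and not the seven-membered one), the cation takes the half-chair with the C5 side chain equatorial and the small C3 silyloxy group axial, and Et3SiH delivers hydride axially through a chair-like transition state anti to the C5 side chain, which should set C1 as (R) with the 2,6-cis arrangement; the acidic work-up removes both TMS groups.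

Step 14
Reactants: 22 (2S,4S,6R)-2-{(1S)-2-[4-(benzyloxy)phenyl]-1-hydroxyethyl}-6-[4-(benzyloxy)-3-methoxyphenyl]tetrahydro-2H-pyran-4-ol
Product: 23 rhoiptelol B, (2S,4S,6R)-2-[(1S)-1-hydroxy-2-(4-hydroxyphenyl)ethyl]-6-(4-hydroxy-3-methoxyphenyl)tetrahydro-2H-pyran-4-ol
Conditions: H2 (1 atm), 10% Pd/C, EtOAc, rt
Reagents that add atoms: none
Why: Hydrogenolysis of the two aryl benzyl ethers over Pd/C in a neutral solvent, stopped after uptake of two equivalents of hydrogen so that the more slowly cleaved benzylic C1–O bond of the ring survives.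

**Compound list**

1 | 4-(benzyloxy)benzyl chloride | ClCc1ccc(OCc2ccccc2)cc1 | starting material
2 | ethynylmagnesium bromide | C#C[Mg]Br | starting material
3 | 1-(benzyloxy)-4-(prop-2-yn-1-yl)benzene | C#CCc1ccc(OCc2ccccc2)cc1 | intermediate
4 | 4-(benzyloxy)-3-methoxybenzaldehyde (O-benzylvanillin) | COc1cc(C=O)ccc1OCc1ccccc1 | starting material
5 | 2-[4-(benzyloxy)-3-methoxyphenyl]-1,3-dithiane | COc1cc(C2SCCCS2)ccc1OCc1ccccc1 | intermediate
6 | (R)-epichlorohydrin | C1O[C@H]1CCl | starting material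
7 | 2-lithio-2-[4-(benzyloxy)-3-methoxyphenyl]-1,3-dithiane | COc1cc(C2([Li])SCCCS2)ccc1OCc1ccccc1 | intermediate
8 | lithium (R)-1-chloro-3-{2-[4-(benzyloxy)-3-methoxyphenyl]-1,3-dithian-2-yl}propan-2-olate | COc1cc(C2(C[C@@H](O[Li])CCl)SCCCS2)ccc1OCc1ccccc1 | intermediate
9 | (R)-2-({2-[4-(benzyloxy)-3-methoxyphenyl]-1,3-dithian-2-yl}methyl)oxirane | COc1cc(C2(C[C@@H]3CO3)SCCCS2)ccc1OCc1ccccc1 | intermediate
10 | lithium 3-[4-(benzyloxy)phenyl]prop-1-yn-1-ide | [Li]C#CCc1ccc(OCc2ccccc2)cc1 | intermediate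
11 | (S)-1-{2-[4-(benzyloxy)-3-methoxyphenyl]-1,3-dithian-2-yl}-6-[4-(benzyloxy)phenyl]hex-4-yn-2-ol | COc1cc(C2(C[C@@H](O)CC#CCc3ccc(OCc4ccccc4)cc3)SCCCS2)ccc1OCc1ccccc1 | intermediate
12 | (S)-1-[4-(benzyloxy)-3-methoxyphenyl]-7-[4-(benzyloxy)phenyl]-3-hydroxyhept-5-yn-1-one | COc1cc(C(=O)C[C@@H](O)CC#CCc2ccc(OCc3ccccc3)cc2)ccc1OCc1ccccc1 | intermediate
13 | (S,Z)-1-[4-(benzyloxy)-3-methoxyphenyl]-7-[4-(benzyloxy)phenyl]-3-hydroxyhept-5-en-1-one | COc1cc(C(=O)C[C@@H](O)C/C=C\Cc2ccc(OCc3ccccc3)cc2)ccc1OCc1ccccc1 | intermediate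
14 | (S)-1-[4-(benzyloxy)-3-methoxyphenyl]-4-{(2R,3S)-3-[4-(benzyloxy)benzyl]oxiran-2-yl}-3-hydroxybutan-1-one (1,3-syn epoxy alcohol) | COc1cc(C(=O)C[C@@H](O)C[C@H]2O[C@H]2Cc2ccc(OCc3ccccc3)cc2)ccc1OCc1ccccc1 | intermediate
15 | (S)-1-[4-(benzyloxy)-3-methoxyphenyl]-4-{(2R,3S)-3-[4-(benzyloxy)benzyl]oxiran-2-yl}-3-(tert-butyldimethylsilyloxy)butan-1-one | COc1cc(C(=O)C[C@@H](O[Si](C)(C)C(C)(C)C)C[C@H]2O[C@H]2Cc2ccc(OCc3ccccc3)cc2)ccc1OCc1ccccc1 | intermediate
16 | (2S,4S)-6-[4-(benzyloxy)-3-methoxyphenyl]-2-{(1S)-2-[4-(benzyloxy)phenyl]-1-hydroxyethyl}-4-(tert-butyldimethylsilyloxy)-3,4-dihydro-2H-pyran-1-ium (hydroxy oxocarbenium ion) | COc1cc(C2=[O+][C@H]([C@@H](O)Cc3ccc(OCc4ccccc4)cc3)C[C@H](O[Si](C)(C)C(C)(C)C)C2)ccc1OCc1ccccc1 | intermediate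
17 | (1S,3S,5S,7S)-5-[4-(benzyloxy)-3-methoxyphenyl]-7-exo-[4-(benzyloxy)benzyl]-3-endo-(tert-butyldimethylsilyloxy)-6,8-dioxabicyclo[3.2.1]octane | COc1cc([C@]23C[C@@H](O[Si](C)(C)C(C)(C)C)C[C@H](O2)[C@H](Cc4ccc(OCc5ccccc5)cc4)O3)ccc1OCc1ccccc1 | intermediate
18 | (1S,3S,5S,7S)-5-[4-(benzyloxy)-3-methoxyphenyl]-7-exo-[4-(benzyloxy)benzyl]-6,8-dioxabicyclo[3.2.1]octan-3-endo-ol | COc1cc([C@]23C[C@@H](O)C[C@H](O2)[C@H](Cc4ccc(OCc5ccccc5)cc4)O3)ccc1OCc1ccccc1 | intermediate
19 | (1S,3R,5S,7S)-5-[4-(benzyloxy)-3-methoxyphenyl]-7-exo-[4-(benzyloxy)benzyl]-6,8-dioxabicyclo[3.2.1]octan-3-exo-yl 4-nitrobenzoate | COc1cc([C@]23C[C@H](OC(=O)c6ccc(cc6)[N+](=O)[O-])C[C@H](O2)[C@H](Cc4ccc(OCc5ccccc5)cc4)O3)ccc1OCc1ccccc1 | intermediate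
20 | (1S,3R,5S,7S)-5-[4-(benzyloxy)-3-methoxyphenyl]-7-exo-[4-(benzyloxy)benzyl]-6,8-dioxabicyclo[3.2.1]octan-3-exo-ol | COc1cc([C@]23C[C@H](O)C[C@H](O2)[C@H](Cc4ccc(OCc5ccccc5)cc4)O3)ccc1OCc1ccccc1 | intermediate
21 | bis(trimethylsilyl) ether of 22: (2R,4S,6S)-2-[4-(benzyloxy)-3-methoxyphenyl]-6-{(1S)-2-[4-(benzyloxy)phenyl]-1-(trimethylsilyloxy)ethyl}-4-(trimethylsilyloxy)tetrahydro-2H-pyran | COc1cc([C@H]2C[C@H](O[Si](C)(C)C)C[C@@H]([C@@H](O[Si](C)(C)C)Cc3ccc(OCc4ccccc4)cc3)O2)ccc1OCc1ccccc1 | intermediate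
22 | (2S,4S,6R)-2-{(1S)-2-[4-(benzyloxy)phenyl]-1-hydroxyethyl}-6-[4-(benzyloxy)-3-methoxyphenyl]tetrahydro-2H-pyran-4-ol | COc1cc([C@H]2C[C@H](O)C[C@@H]([C@@H](O)Cc3ccc(OCc4ccccc4)cc3)O2)ccc1OCc1ccccc1 | intermediate
23 | rhoiptelol B, (2S,4S,6R)-2-[(1S)-1-hydroxy-2-(4-hydroxyphenyl)ethyl]-6-(4-hydroxy-3-methoxyphenyl)tetrahydro-2H-pyran-4-ol | COc1cc([C@H]2C[C@H](O)C[C@@H]([C@@H](O)Cc3ccc(O)cc3)O2)ccc1O | target

**Step count and risks**

Total step count: 14. Longest linear sequence: 13 steps (steps 2–14, from aldehyde 4); step 1 is a one-step branch to alkyne 3.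

The three steps most likely to fail:

(i) The directed epoxidation (step 7). Oxygen delivery may show poor facial selectivity because the ketone can also bind vanadium, and the Lewis-acidic catalyst may induce premature cyclisation of the unprotected epoxy alcohol (5-endo attack of the C3 hydroxyl on C6). The fallback sets out from alcohol 11 and replaces the metal-directed delivery by an iodocarbonate cyclisation. Boc2O/DMAP should convert 11 into the tert-butyl carbonate F1. MeI/CaCO3 hydrolysis of the dithiane should give the keto carbonate F2, and Lindlar reduction the Z-alkene F3. IBr in toluene at −85 °C should then close the six-membered carbonate through a chair with both substituents equatorial, placing oxygen on C5 syn to the C3 oxygen and iodine anti on C6, to give the iodocarbonate F4. K2CO3 in MeOH should cleave the carbonate, and the C5 alkoxide should displace iodide with inversion at C6. This comes back to the route at the syn cis-epoxy alcohol 14, without any Lewis acid.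

(ii) The key cascade (step 9). The activated epoxide may be consumed by other pathways (attack of the silyl ether oxygen at C6, a 1,2-hydride shift, or participation of the benzyloxyphenyl ring) faster than it is captured by the carbonyl oxygen. The fallback sets out from epoxy alcohol 14 and lets a tethered carbamate, a stronger internal nucleophile, open the epoxide at the same carbon with the same inversion. Phenyl isocyanate should give the phenylcarbamate F5. BF3·OEt2 should then let the carbamate carbonyl oxygen open the epoxide at C5 (6-exo) to the cyclic iminocarbonate F6, which dilute aqueous acid should hydrolyse to the cyclic carbonate F7 with the C6 hydroxyl free. K2CO3/MeOH should give the (3S,5S,6S)-triol ketone F8, and CSA in CH2Cl2 should close the ketal by ordinary keto-diol ketalisation. This comes back to the route at alcohol 18.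

(iii) The Mitsunobu inversion (step 11). Activation of the hindered endo hydroxyl may be slow, and the axial oxyphosphonium ion may undergo E2 elimination through the antiperiplanar axial hydrogens on C2 and C4. The fallback sets out from silyl ether 17 and corrects C3 after ring opening by oxidation and reduction instead of substitution. Et3SiH/TMSOTf with acidic work-up should give the all-cis tetrahydropyran alcohol F9 (C3 silyloxy group equatorial, C6 hydroxyl free). NaH/BnBr should give the benzyl ether F10, and TBAF the equatorial alcohol F11. Dess–Martin periodinane should give the tetrahydropyran-4-one F12. L-Selectride, which attacks 2,6-cis-tetrahydropyran-4-ones from the equatorial side, should give the axial alcohol F13, the tribenzyl ether of the target. Hydrogenolysis over Pd/C comes back to the route at 23.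

**Further compounds**

F1 | step 7 | tert-butyl (S)-1-{2-[4-(benzyloxy)-3-methoxyphenyl]-1,3-dithian-2-yl}-6-[4-(benzyloxy)phenyl]hex-4-yn-2-yl carbonate | COc1cc(C2(C[C@@H](OC(=O)OC(C)(C)C)CC#CCc3ccc(OCc4ccccc4)cc3)SCCCS2)ccc1OCc1ccccc1
F2 | step 7 | tert-butyl (S)-1-[4-(benzyloxy)-3-methoxyphenyl]-7-[4-(benzyloxy)phenyl]-1-oxohept-5-yn-3-yl carbonate | COc1cc(C(=O)C[C@@H](OC(=O)OC(C)(C)C)CC#CCc2ccc(OCc3ccccc3)cc2)ccc1OCc1ccccc1
F3 | step 7 | tert-butyl (S,Z)-1-[4-(benzyloxy)-3-methoxyphenyl]-7-[4-(benzyloxy)phenyl]-1-oxohept-5-en-3-yl carbonate | COc1cc(C(=O)C[C@@H](OC(=O)OC(C)(C)C)C/C=C\Cc2ccc(OCc3ccccc3)cc2)ccc1OCc1ccccc1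
F4 | step 7 | (4S,6R)-4-{2-[4-(benzyloxy)-3-methoxyphenyl]-2-oxoethyl}-6-{(1R)-2-[4-(benzyloxy)phenyl]-1-iodoethyl}-1,3-dioxan-2-one | COc1cc(C(=O)C[C@@H]2C[C@H]([C@H](I)Cc3ccc(OCc4ccccc4)cc3)OC(=O)O2)ccc1OCc1ccccc1
F5 | step 9 | (S)-4-[4-(benzyloxy)-3-methoxyphenyl]-1-{(2R,3S)-3-[4-(benzyloxy)benzyl]oxiran-2-yl}-4-oxobutan-2-yl phenylcarbamate | COc1cc(C(=O)C[C@@H](OC(=O)Nc2ccccc2)C[C@H]2O[C@H]2Cc2ccc(OCc3ccccc3)cc2)ccc1OCc1ccccc1
F6 | step 9 | 1-[4-(benzyloxy)-3-methoxyphenyl]-2-[(4S,6S)-6-{(1S)-2-[4-(benzyloxy)phenyl]-1-hydroxyethyl}-2-(phenylimino)-1,3-dioxan-4-yl]ethan-1-one | COc1cc(C(=O)C[C@@H]2C[C@@H]([C@@H](O)Cc3ccc(OCc4ccccc4)cc3)OC(=Nc3ccccc3)O2)ccc1OCc1ccccc1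
F7 | step 9 | (4S,6S)-4-{2-[4-(benzyloxy)-3-methoxyphenyl]-2-oxoethyl}-6-{(1S)-2-[4-(benzyloxy)phenyl]-1-hydroxyethyl}-1,3-dioxan-2-one | COc1cc(C(=O)C[C@@H]2C[C@@H]([C@@H](O)Cc3ccc(OCc4ccccc4)cc3)OC(=O)O2)ccc1OCc1ccccc1
F8 | step 9 | (3S,5S,6S)-1-[4-(benzyloxy)-3-methoxyphenyl]-7-[4-(benzyloxy)phenyl]-3,5,6-trihydroxyheptan-1-one | COc1cc(C(=O)C[C@@H](O)C[C@H](O)[C@@H](O)Cc2ccc(OCc3ccccc3)cc2)ccc1OCc1ccccc1
F9 | step 11 | (S)-2-[4-(benzyloxy)phenyl]-1-{(2S,4R,6R)-6-[4-(benzyloxy)-3-methoxyphenyl]-4-(tert-butyldimethylsilyloxy)tetrahydro-2H-pyran-2-yl}ethan-1-ol | COc1cc([C@H]2C[C@@H](O[Si](C)(C)C(C)(C)C)C[C@@H]([C@@H](O)Cc3ccc(OCc4ccccc4)cc3)O2)ccc1OCc1ccccc1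
F10 | step 11 | (2S,4R,6R)-2-{(1S)-1-(benzyloxy)-2-[4-(benzyloxy)phenyl]ethyl}-6-[4-(benzyloxy)-3-methoxyphenyl]-4-(tert-butyldimethylsilyloxy)tetrahydro-2H-pyran | COc1cc([C@H]2C[C@@H](O[Si](C)(C)C(C)(C)C)C[C@@H]([C@@H](OCc5ccccc5)Cc3ccc(OCc4ccccc4)cc3)O2)ccc1OCc1ccccc1
F11 | step 11 | (2S,4R,6R)-2-{(1S)-1-(benzyloxy)-2-[4-(benzyloxy)phenyl]ethyl}-6-[4-(benzyloxy)-3-methoxyphenyl]tetrahydro-2H-pyran-4-ol | COc1cc([C@H]2C[C@@H](O)C[C@@H]([C@@H](OCc5ccccc5)Cc3ccc(OCc4ccccc4)cc3)O2)ccc1OCc1ccccc1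
F12 | step 11 | (2S,6R)-2-{(1S)-1-(benzyloxy)-2-[4-(benzyloxy)phenyl]ethyl}-6-[4-(benzyloxy)-3-methoxyphenyl]tetrahydro-4H-pyran-4-one | COc1cc([C@H]2CC(=O)C[C@@H]([C@@H](OCc5ccccc5)Cc3ccc(OCc4ccccc4)cc3)O2)ccc1OCc1ccccc1
F13 | step 11 | (2S,4S,6R)-2-{(1S)-1-(benzyloxy)-2-[4-(benzyloxy)phenyl]ethyl}-6-[4-(benzyloxy)-3-methoxyphenyl]tetrahydro-2H-pyran-4-ol | COc1cc([C@H]2C[C@H](O)C[C@@H]([C@@H](OCc5ccccc5)Cc3ccc(OCc4ccccc4)cc3)O2)ccc1OCc1ccccc1
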